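The farnesyl chain is cut at its benzylic C1''–C2'' bond and at the C3''–methyl bond, tracing ring A to a 2,6-bis(methoxymethoxy)benzyl chloride whose para oxygen (the later O1) is a tosylate, and the chain to a terminal dienyne. One operation (zirconium-catalysed methylalumination, then nickel-catalysed coupling of the alkenylalane) builds the E-trisubstituted C2''=C3'' alkene and joins it to C1'' on C6 of ring A without any allyl intermediate. The chloride carbon is the former formyl carbon of phloroglucinaldehyde, so the chain sits between O5 and O7. Ring C follows by ortho-formylation, chromone formation and rhodium-catalysed asymmetric arylation, which sets C2 as S.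

Key step: step 7

Remark: the target is read as the (2S)-flavanone with a 2E,6E chain; the para oxygen of the benzylic chloride is carried as an arenesulfonate because a benzylic chloride with three ether-type donors in the ortho and para positions would ionise readily, whereas the electron-poor sulfonate should make the chloride isolable and slow to ionise under the Lewis acidic alane.

Step 1
Reactants: 1 2,4,6-trihydroxybenzaldehyde
Product: 2 4-formyl-3,5-dihydroxyphenyl 4-methylbenzenesulfonate
Conditions: TsCl (1.0 equiv), Et3N (1.05 equiv), THF, −20 → 0 °C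
Reagents that add atoms: p-toluenesulfonyl chloride, Cc1ccc(cc1)S(=O)(=O)Cl
Why: O-sulfonylation should go to the 4-OH, which is the most acidic (para to the formyl group) and unhindered, whereas the 2- and 6-OH are flanked by the formyl group and hydrogen-bonded to it.

Step 2
Reactants: 2 4-formyl-3,5-dihydroxyphenyl 4-methylbenzenesulfonate
Product: 3 4-formyl-3,5-bis(methoxymethoxy)phenyl 4-methylbenzenesulfonate
Conditions: NaH (2.4 equiv), MOMCl (2.6 equiv), DMF, 0 °C → rt
Reagents that add atoms: chloromethyl methyl ether, COCCl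
Why: Williamson-type O-alkylation of both sodium phenoxides (MOM protection), forced by NaH because these hydroxyls are hydrogen-bonded; the aryl sulfonate is inert to hydride base and phenoxide at this temperature.

Step 3
Reactants: 3 4-formyl-3,5-bis(methoxymethoxy)phenyl 4-methylbenzenesulfonate
Product: 4 4-(hydroxymethyl)-3,5-bis(methoxymethoxy)phenyl 4-methylbenzenesulfonate
Conditions: NaBH4, THF/MeOH (4:1), 0 °C
Reagents that add atoms: none
Why: Hydride reduction of the aldehyde to the benzylic alcohol; acetals and the sulfonate do not react with NaBH4.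

Step 4
Reactants: 4 4-(hydroxymethyl)-3,5-bis(methoxymethoxy)phenyl 4-methylbenzenesulfonate
Product: 5 4-(chloromethyl)-3,5-bis(methoxymethoxy)phenyl 4-methylbenzenesulfonate
Conditions: PPh3, NCS (premixed), THF, 0 °C → rt
Reagents that add atoms: N-chlorosuccinimide, O=C1CCC(=O)N1Cl
Why: Appel-type chlorination through the alkoxyphosphonium ion runs under neutral conditions, so the MOM acetals survive, and the para sulfonate should keep the chloride from ionising during isolation.

Step 5
Reactants: 6 geranyl bromide [(2E)-1-bromo-3,7-dimethylocta-2,6-diene]; 7 1-(trimethylsilyl)propyne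
Product: 9 trimethyl[(5E)-6,10-dimethylundeca-5,9-dien-1-yn-1-yl]silane, via lithiated silylpropyne 8 (not isolated)
Conditions: 7, n-BuLi, THF, −78 → −20 °C; then 6, −78 °C → rt
Reagents that add atoms: none
Why: Propargylic lithiation of the silylpropyne followed by SN2 alkylation with the primary allylic bromide; the silyl group steers attack to the propargylic terminus and the existing E alkene is not touched.

Step 6
Reactants: 9 trimethyl[(5E)-6,10-dimethylundeca-5,9-dien-1-yn-1-yl]silane
Product: 10 (5E)-6,10-dimethylundeca-5,9-dien-1-yne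
Conditions: K2CO3 (0.2 equiv), MeOH, rt
Reagents that add atoms: none
Why: Base-catalysed methanolysis of the alkynyl C–Si bond (protodesilylation) frees the terminal alkyne.

Step 7
Reactants: 10 (5E)-6,10-dimethylundeca-5,9-dien-1-yne; 5 4-(chloromethyl)-3,5-bis(methoxymethoxy)phenyl 4-methylbenzenesulfonate
Product: 12 3,5-bis(methoxymethoxy)-4-[(2E,6E)-3,7,11-trimethyldodeca-2,6,10-trien-1-yl]phenyl 4-methylbenzenesulfonate, via alkenylalane 11 (not isolated)
Conditions: Me3Al (2.0 equiv), Cp2ZrCl2 (0.25 equiv), ClCH2CH2Cl, 0 °C → rt; volatiles removed, THF; then 5 (0.85 equiv), NiCl2(PPh3)2 (5 mol%) pre-reduced with n-BuLi (10 mol%), THF, −20 °C → rt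
Reagents that add atoms: trimethylaluminium, C[Al](C)C
Why: Cp2ZrCl2-catalysed methylalumination adds methyl and aluminium syn across the terminal alkyne of 10, methyl to the internal and aluminium to the terminal carbon, so alane 11 should form as the E isomer only while the isolated trisubstituted alkenes stay untouched. Zerovalent nickel, made from NiCl2(PPh3)2 and n-BuLi, inserts into the benzylic C–Cl bond of 5, the alkenyl group passes from aluminium to nickel, and reductive elimination forms the C1''–C2'' bond with retention of alkene geometry. The closest known reaction type is the Negishi carboalumination followed by nickel-catalysed coupling of alkenylalanes with benzylic chlorides, the established way to attach polyprenyl chains to arenes and quinones. No ring is closed and no stereocentre is formed; the only stereochemical element, the C2''=C3'' geometry, is fixed by the syn addition. The step needs chemoselectivity for the benzylic chloride over the aryl sulfonate and over Lewis-acid ionisation: a triphenylphosphine–nickel catalyst at or below room temperature adds to the C–Cl bond far faster than to the aryl C–O bond, and the electron-withdrawing sulfonate para to the CH2Cl group disfavours the benzylic cation. Because the chain carbon is the former formyl carbon and neither an allyl metal nor an allyl cation intervenes, ring-positional isomers, SN2' transposition and E/Z scrambling are all excluded.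

Step 8
Reactants: 12 3,5-bis(methoxymethoxy)-4-[(2E,6E)-farnesyl]phenyl 4-methylbenzenesulfonate
Product: 13 3,5-bis(methoxymethoxy)-4-[(2E,6E)-3,7,11-trimethyldodeca-2,6,10-trien-1-yl]phenol
Conditions: KOH (10 equiv), MeOH/THF/H2O, 65 °C, argon
Reagents that add atoms: none
Why: Hydroxide attacks sulfur and cleaves the S–O bond of the aryl sulfonate (saponification of an aryl tosylate); MOM acetals and isolated alkenes are stable to base.

Step 9
Reactants: 13 3,5-bis(methoxymethoxy)-4-[(2E,6E)-farnesyl]phenol
Product: 15 6-hydroxy-2,4-bis(methoxymethoxy)-3-[(2E,6E)-3,7,11-trimethyldodeca-2,6,10-trien-1-yl]benzaldehyde, via hydroxymethylphenol 14 (not isolated)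
Conditions: MgCl2 (2 equiv), Et3N (4 equiv), (CH2O)n (6 equiv), THF, reflux; cold aq. NH4Cl
Reagents that add atoms: paraformaldehyde (as formaldehyde), C=O
Why: Casnati–Skattebøl ortho-formylation: the magnesium phenoxide delivers formaldehyde to an ortho carbon (both are equivalent, para is blocked by the chain) and a second formaldehyde oxidises the salicyl alkoxide by Oppenauer-type hydride transfer, all under non-acidic conditions.

Step 10
Reactants: 15 6-hydroxy-2,4-bis(methoxymethoxy)-3-[(2E,6E)-farnesyl]benzaldehyde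
Product: 16 2-(1-hydroxyprop-2-yn-1-yl)-3,5-bis(methoxymethoxy)-4-[(2E,6E)-3,7,11-trimethyldodeca-2,6,10-trien-1-yl]phenol (racemic at the carbinol carbon)
Conditions: HC≡CMgBr (3 equiv), THF, 0 °C → rt; cold aq. NH4Cl; crude product used directly
Reagents that add atoms: ethynylmagnesium bromide, C#C[Mg]Br
Why: Grignard addition of the acetylide to the aldehyde after deprotonation of the phenol; the carbinol centre forms as a racemate and is destroyed by the oxidation in step 11.

Step 11
Reactants: 16 2-(1-hydroxyprop-2-yn-1-yl)-3,5-bis(methoxymethoxy)-4-[(2E,6E)-farnesyl]phenol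
Product: 19 5,7-bis(methoxymethoxy)-6-[(2E,6E)-3,7,11-trimethyldodeca-2,6,10-trien-1-yl]-4H-chromen-4-one, via ynone 17 (not isolated), via enaminone 18 (not isolated)
Conditions: MnO2 (15 equiv), CH2Cl2, rt; filtration; Et2NH (2 equiv), EtOH, rt; then AcOH (5 equiv), 50 °C
Reagents that add atoms: none
Why: MnO2 oxidises the benzylic–propargylic alcohol selectively, diethylamine adds to the terminal ynone in conjugate fashion, and the chelated phenol closes the pyranone ring by 6-endo addition–elimination (oxa-Michael addition, loss of the amine).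

Step 12
Reactants: 20 5-bromoresorcinol (5-bromobenzene-1,3-diol)
Product: 21 1-bromo-3,5-bis(methoxymethoxy)benzene
Conditions: MOMCl (2.6 equiv), i-Pr2NEt (3 equiv), CH2Cl2, 0 °C → rt
Reagents that add atoms: chloromethyl methyl ether, COCCl
Why: Standard O-alkylation of two unhindered phenols to MOM ethers.

Step 13
Reactants: 21 1-bromo-3,5-bis(methoxymethoxy)benzene
Product: 24 [3,5-bis(methoxymethoxy)phenyl]boronic acid, via aryllithium 22 (not isolated), via lithium borate 23 (not isolated)
Conditions: n-BuLi, THF, −78 °C; B(Oi-Pr)3, −78 °C → rt; aq. HCl to pH 5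
Reagents that add atoms: triisopropyl borate, CC(C)OB(OC(C)C)OC(C)C; water, O
Why: Bromine–lithium exchange is faster than ortho-deprotonation at −78 °C, the aryllithium is trapped by the borate, and mild hydrolysis gives the boronic acid without loss of the MOM groups.

Step 14
Reactants: 19 5,7-bis(methoxymethoxy)-6-[(2E,6E)-farnesyl]-4H-chromen-4-one; 24 [3,5-bis(methoxymethoxy)phenyl]boronic acid
Product: 25 (2S)-2-[3,5-bis(methoxymethoxy)phenyl]-5,7-bis(methoxymethoxy)-6-[(2E,6E)-3,7,11-trimethyldodeca-2,6,10-trien-1-yl]chroman-4-one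
Conditions: 24 (3 equiv), [RhCl(C2H4)2]2 (2.5 mol%), (S)-MeO-F12-BIPHEP [(S)-6,6'-dimethoxy-2,2'-bis[bis(3,4,5-trifluorophenyl)phosphino]biphenyl] (5.5 mol%), KOH (10 mol%), toluene/H2O (10:1), 40 °C
Reagents that add atoms: none
Why: Hayashi–Miyaura rhodium-catalysed asymmetric 1,4-addition: the aryl group passes from boron to rhodium and inserts the C2=C3 bond on the face left open by the (S)-biaryl bisphosphine, which by the quadrant model for cyclic enones should give 2S (the antipodal ligand would be used if the sense proved opposite), and water protonates the rhodium enolate before it can ring-open.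

Step 15
Reactants: 25 (2S)-2-[3,5-bis(methoxymethoxy)phenyl]-5,7-bis(methoxymethoxy)-6-[(2E,6E)-farnesyl]chroman-4-one
Product: 26 (2S)-2-(3,5-dihydroxyphenyl)-5,7-dihydroxy-6-[(2E,6E)-3,7,11-trimethyldodeca-2,6,10-trien-1-yl]chroman-4-one (CNP0186816.1)
Conditions: 3 M aq. HCl/MeOH (1:5), 50 °C, argon
Reagents that add atoms: none
Why: Acid-catalysed transacetalisation of the four MOM ethers to methanol, the usual final deprotection for prenylated flavanones; moderate temperature should keep the phenols from adding to the chain alkenes and leave C2 untouched.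

Compound list
1 | 2,4,6-trihydroxybenzaldehyde | O=Cc1c(O)cc(O)cc1O | starting material
2 | 4-formyl-3,5-dihydroxyphenyl 4-methylbenzenesulfonate | Cc1ccc(cc1)S(=O)(=O)Oc1cc(O)c(C=O)c(O)c1 | intermediate
3 | 4-formyl-3,5-bis(methoxymethoxy)phenyl 4-methylbenzenesulfonate | Cc1ccc(cc1)S(=O)(=O)Oc1cc(OCOC)c(C=O)c(OCOC)c1 | intermediate
4 | 4-(hydroxymethyl)-3,5-bis(methoxymethoxy)phenyl 4-methylbenzenesulfonate | Cc1ccc(cc1)S(=O)(=O)Oc1cc(OCOC)c(CO)c(OCOC)c1 | intermediate
5 | 4-(chloromethyl)-3,5-bis(methoxymethoxy)phenyl 4-methylbenzenesulfonate | Cc1ccc(cc1)S(=O)(=O)Oc1cc(OCOC)c(CCl)c(OCOC)c1 | intermediate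
6 | geranyl bromide, (2E)-1-bromo-3,7-dimethylocta-2,6-diene | CC(C)=CCC/C(C)=C/CBr | starting material
7 | 1-(trimethylsilyl)propyne | CC#C[Si](C)(C)C | starting material
8 | 3-lithio-1-(trimethylsilyl)propyne (not isolated) | [Li]CC#C[Si](C)(C)C | intermediate
9 | trimethyl[(5E)-6,10-dimethylundeca-5,9-dien-1-yn-1-yl]silane | CC(C)=CCC/C(C)=C/CCC#C[Si](C)(C)C | intermediate
10 | (5E)-6,10-dimethylundeca-5,9-dien-1-yne | CC(C)=CCC/C(C)=C/CCC#C | intermediate
11 | dimethyl[(1E,5E)-2,6,10-trimethylundeca-1,5,9-trien-1-yl]alane (not isolated) | CC(C)=CCC/C(C)=C/CC/C(C)=C/[Al](C)C | intermediate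
12 | 3,5-bis(methoxymethoxy)-4-[(2E,6E)-3,7,11-trimethyldodeca-2,6,10-trien-1-yl]phenyl 4-methylbenzenesulfonate | CC(C)=CCC/C(C)=C/CC/C(C)=C/Cc1c(OCOC)cc(OS(=O)(=O)c2ccc(C)cc2)cc1OCOC | intermediate
13 | 3,5-bis(methoxymethoxy)-4-[(2E,6E)-3,7,11-trimethyldodeca-2,6,10-trien-1-yl]phenol | CC(C)=CCC/C(C)=C/CC/C(C)=C/Cc1c(OCOC)cc(O)cc1OCOC | intermediate
14 | 2-(hydroxymethyl)-3,5-bis(methoxymethoxy)-4-[(2E,6E)-farnesyl]phenol, as its magnesium salt (not isolated) | CC(C)=CCC/C(C)=C/CC/C(C)=C/Cc1c(OCOC)cc(O)c(CO)c1OCOC | intermediate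
15 | 6-hydroxy-2,4-bis(methoxymethoxy)-3-[(2E,6E)-3,7,11-trimethyldodeca-2,6,10-trien-1-yl]benzaldehyde | CC(C)=CCC/C(C)=C/CC/C(C)=C/Cc1c(OCOC)cc(O)c(C=O)c1OCOC | intermediate
16 | 2-(1-hydroxyprop-2-yn-1-yl)-3,5-bis(methoxymethoxy)-4-[(2E,6E)-farnesyl]phenol, racemic | CC(C)=CCC/C(C)=C/CC/C(C)=C/Cc1c(OCOC)cc(O)c(C(O)C#C)c1OCOC | intermediate
17 | 1-[6-hydroxy-2,4-bis(methoxymethoxy)-3-[(2E,6E)-farnesyl]phenyl]prop-2-yn-1-one (not isolated) | CC(C)=CCC/C(C)=C/CC/C(C)=C/Cc1c(OCOC)cc(O)c(C(=O)C#C)c1OCOC | intermediate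
18 | (2E)-3-(diethylamino)-1-[6-hydroxy-2,4-bis(methoxymethoxy)-3-[(2E,6E)-farnesyl]phenyl]prop-2-en-1-one (not isolated) | CC(C)=CCC/C(C)=C/CC/C(C)=C/Cc1c(OCOC)cc(O)c(C(=O)/C=C/N(CC)CC)c1OCOC | intermediate
19 | 5,7-bis(methoxymethoxy)-6-[(2E,6E)-3,7,11-trimethyldodeca-2,6,10-trien-1-yl]-4H-chromen-4-one | CC(C)=CCC/C(C)=C/CC/C(C)=C/Cc1c(OCOC)cc2occc(=O)c2c1OCOC | intermediate
20 | 5-bromoresorcinol | Oc1cc(O)cc(Br)c1 | starting material
21 | 1-bromo-3,5-bis(methoxymethoxy)benzene | COCOc1cc(Br)cc(OCOC)c1 | intermediate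
22 | [3,5-bis(methoxymethoxy)phenyl]lithium (not isolated) | [Li]c1cc(OCOC)cc(OCOC)c1 | intermediate
23 | lithium [3,5-bis(methoxymethoxy)phenyl]tri(propan-2-yloxy)borate (not isolated) | [Li+].CC(C)O[B-](OC(C)C)(OC(C)C)c1cc(OCOC)cc(OCOC)c1 | intermediate
24 | [3,5-bis(methoxymethoxy)phenyl]boronic acid | OB(O)c1cc(OCOC)cc(OCOC)c1 | intermediate
25 | (2S)-2-[3,5-bis(methoxymethoxy)phenyl]-5,7-bis(methoxymethoxy)-6-[(2E,6E)-3,7,11-trimethyldodeca-2,6,10-trien-1-yl]chroman-4-one | CC(C)=CCC/C(C)=C/CC/C(C)=C/Cc1c(OCOC)cc2c(c1OCOC)C(=O)C[C@@H](c1cc(OCOC)cc(OCOC)c1)O2 | intermediate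
26 | (2S)-2-(3,5-dihydroxyphenyl)-5,7-dihydroxy-6-[(2E,6E)-3,7,11-trimethyldodeca-2,6,10-trien-1-yl]chroman-4-one | CC(C)=CCC/C(C)=C/CC/C(C)=C/Cc1c(O)cc2c(c1O)C(=O)C[C@@H](c1cc(O)cc(O)c1)O2 | target

Total step count: 15. Longest linear sequence: 11 steps (steps 1–4, 7–11, 14, 15).

Steps most likely to fail

Step 7. The benzylic chloride may ionise under the Lewis acidic alane, methyl may be transferred in place of the alkenyl group, or the alane may be protonated before coupling. The fallback reverses the polarity of the two partners and sets out from 10 and 5. Alane 11, made from 10 as before, would be quenched with iodine at −30 °C to give the alkenyl iodide (1E,5E)-1-iodo-2,6,10-trimethylundeca-1,5,9-triene F1. Chloride 5 would be converted with zinc dust and LiCl in THF into the benzylic zinc reagent [2,6-bis(methoxymethoxy)-4-(tosyloxy)benzyl]zinc chloride F2. Negishi coupling of F2 with F1 under Pd(PPh3)4 (zerovalent palladium) in THF at room temperature, which retains the alkene geometry, comes back to the route at 12.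

Step 14. Insertion into the electron-rich, peri-substituted chromone may be slow, so that protodeboronation wins, the facial selectivity may be poor, or the rhodium enolate may open to a chalcone. The fallback separates bond formation from stereocontrol and sets out from 19 and 21. Bromide 21 with magnesium would give the Grignard reagent [3,5-bis(methoxymethoxy)phenyl]magnesium bromide F3. Its copper-catalysed conjugate addition to 19 (CuBr·SMe2, TMSCl, THF, −78 °C) should give the silyl enol ether 2-aryl-4-(trimethylsilyloxy)-2H-chromene F4, hydrolysed on work-up to the racemic flavanone rac-25 F5. Kinetic resolution by asymmetric transfer hydrogenation with RuCl[(R,R)-TsDPEN](p-cymene) in HCO2H/Et3N is expected to reduce the 2R enantiomer to the cis alcohol (2R,4R)-flavan-4-ol F6. The 2S ketone would be left behind, and the route is rejoined at 25; the sense of the resolution would be confirmed before use.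

Step 11. The electron-rich hydroxybenzylic alcohol may ionise to a quinone methide or be over-oxidised, the terminal ynone may polymerise, or closure may go 5-exo. The fallback builds C2 from a formamide acetal and sets out from 15. Addition of MeMgBr (3 equiv) would give the magnesium alkoxide of 2-(1-hydroxyethyl)-3,5-bis(methoxymethoxy)-4-farnesylphenol F7. This would be oxidised in the same flask with 1,1'-(azodicarbonyl)dipiperidine (Mukaiyama oxidation of magnesium alkoxides) to the acetophenone 1-[6-hydroxy-2,4-bis(methoxymethoxy)-3-farnesylphenyl]ethanone F8. Condensation with DMF dimethyl acetal in toluene at 80 °C would give the enaminone (2E)-3-(dimethylamino)-1-[6-hydroxy-2,4-bis(methoxymethoxy)-3-farnesylphenyl]prop-2-en-1-one F9. Warming F9 in AcOH at 60 °C would close the ring with loss of dimethylamine and return to the route at 19.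

Further compounds
F1 | step 7 | (1E,5E)-1-iodo-2,6,10-trimethylundeca-1,5,9-triene | CC(C)=CCC/C(C)=C/CC/C(C)=C/I
F2 | step 7 | [2,6-bis(methoxymethoxy)-4-(tosyloxy)benzyl]zinc chloride | Cl[Zn]Cc1c(OCOC)cc(OS(=O)(=O)c2ccc(C)cc2)cc1OCOC
F3 | step 14 | [3,5-bis(methoxymethoxy)phenyl]magnesium bromide | Br[Mg]c1cc(OCOC)cc(OCOC)c1
F4 | step 14 | racemic 2-[3,5-bis(methoxymethoxy)phenyl]-5,7-bis(methoxymethoxy)-6-[(2E,6E)-farnesyl]-4-(trimethylsilyloxy)-2H-chromene | CC(C)=CCC/C(C)=C/CC/C(C)=C/Cc1c(OCOC)cc2c(c1OCOC)C(O[Si](C)(C)C)=CC(c1cc(OCOC)cc(OCOC)c1)O2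
F5 | step 14 | racemic 2-[3,5-bis(methoxymethoxy)phenyl]-5,7-bis(methoxymethoxy)-6-[(2E,6E)-farnesyl]chroman-4-one | CC(C)=CCC/C(C)=C/CC/C(C)=C/Cc1c(OCOC)cc2c(c1OCOC)C(=O)CC(c1cc(OCOC)cc(OCOC)c1)O2
F6 | step 14 | (2R,4R)-2-[3,5-bis(methoxymethoxy)phenyl]-5,7-bis(methoxymethoxy)-6-[(2E,6E)-farnesyl]chroman-4-ol | CC(C)=CCC/C(C)=C/CC/C(C)=C/Cc1c(OCOC)cc2c(c1OCOC)[C@H](O)C[C@H](c1cc(OCOC)cc(OCOC)c1)O2
F7 | step 11 | racemic 2-(1-hydroxyethyl)-3,5-bis(methoxymethoxy)-4-[(2E,6E)-farnesyl]phenol (as magnesium alkoxide) | CC(C)=CCC/C(C)=C/CC/C(C)=C/Cc1c(OCOC)cc(O)c(C(C)O)c1OCOC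
F8 | step 11 | 1-[6-hydroxy-2,4-bis(methoxymethoxy)-3-[(2E,6E)-farnesyl]phenyl]ethanone | CC(C)=CCC/C(C)=C/CC/C(C)=C/Cc1c(OCOC)cc(O)c(C(C)=O)c1OCOC
F9 | step 11 | (2E)-3-(dimethylamino)-1-[6-hydroxy-2,4-bis(methoxymethoxy)-3-[(2E,6E)-farnesyl]phenyl]prop-2-en-1-one | CC(C)=CCC/C(C)=C/CC/C(C)=C/Cc1c(OCOC)cc(O)c(C(=O)/C=C/N(C)C)c1OCOC
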